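**Retrosynthetic overview**

1. Ring A (C4a–C5–C6–C7–C8–C8a) is cut into a 2-methylmalonyl C3 unit (C5, C6, C7) and the C4a=C8a(O1)–C8 triad of a spiro-dihydropyran enol ether: an Effenberger-type [3+3] cyclization with methylmalonyl dichloride forms C4a–C5 and C7–C8 (the gem-dimethyl centre); the 7-OH is methylated last.
2. Enabling feature: ring A is a β-triketone-level ring in which C8a is an enol ether carbon bound to the pyran oxygen O1 and flanked by the nucleophilic C4a and by C8 (an isopropyl methine before the step), while C5/C6/C7 form a symmetric malonyl unit. Because O1 is locked in the pyran ring, only C,C-annulation is open, and the positions of O1 and OMe are unambiguous.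
3. Pyran ring (O1–C2 and C3–C4 bonds): three-component Knoevenagel/hetero-Diels–Alder reaction of isobutyraldehyde, allyl isobutyrylacetate and the exocyclic methylene of a muurolane-type 4(15),5-diene; the allyl ester is a removable activating group.
4. Decalin: (R)-citronellal plus methyl vinyl ketone by enamine catalysis (sets C4a'), aldol condensation (ring 1), Lewis-acid ene cyclization (ring 2, sets C8'), dehydrogenation, Wittig methylenation.
5. Ring order: cyclohexenone (ring 1) → decalin (ring 2) → dihydropyran → ring A.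

Key step: step 11

Remark: locants follow spiro[chromene-2,2'-naphthalene] numbering (O1, C2 spiro, C3, C4, C4a, C5–C8, C8a; primed locants for the decalin); the SMILES is read as the (2S,4R,4a'R,5'R,8'S) isomer, and methylmalonyl dichloride is prepared (step 10) because its commercial supply is uncertain.

**Route**

Step 1
Reactants: 1 (3R)-3,7-dimethyloct-6-enal [(R)-citronellal]; 2 but-3-en-2-one (methyl vinyl ketone)
Product: 3 (2R,3R)-3,7-dimethyl-2-(3-oxobutyl)oct-6-enal
Conditions: (R)-2-[diphenyl(trimethylsilyloxy)methyl]pyrrolidine (10 mol %), ethyl 3,4-dihydroxybenzoate (20 mol %), neat, 4 °C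
Reagents that add atoms: none
Why: Enamine-catalysed Michael addition of an aldehyde to an enone; the (R)-catalyst shields one face of the E-enamine, so the new C2 centre (later C4a') should form as 2R under catalyst control, while the C3 methyl centre of (R)-citronellal is carried through unchanged.

Step 2
Reactants: 3 (2R,3R)-3,7-dimethyl-2-(3-oxobutyl)oct-6-enal
Product: 4 (4R)-4-[(2R)-6-methylhept-5-en-2-yl]cyclohex-2-en-1-one
Conditions: LiOH·H2O (0.3 equiv), i-PrOH, 23 °C
Reagents that add atoms: none
Why: Intramolecular aldol condensation of the methyl ketone onto the aldehyde; the mild base is chosen so that ring closure outruns epimerisation of the aldehyde α-centre, which afterwards is the non-acidic γ-carbon C4 of the enone.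

Step 3
Reactants: 4 (4R)-4-[(2R)-6-methylhept-5-en-2-yl]cyclohex-2-en-1-one
Product: 5 (4aR,5R,8R,8aR)-5-methyl-8-(prop-1-en-2-yl)octahydronaphthalen-2(1H)-one
Conditions: MeAlCl2 (1.5 equiv), CH2Cl2, −78 → −20 °C; 1 M HCl quench
Reagents that add atoms: none
Why: Lewis-acid-promoted intramolecular conjugate ene (Michael–ene) cyclization of the trisubstituted alkene onto the enone β-carbon, the enone counterpart of the ene cyclization of citronellal-derived alkylidene malonates; axial attack through a chair-like transition state with the C5 methyl and the reacting alkene equatorial should give the cis-fused decalone and set C8 (isopropenyl trans to the C5 methyl) and C8a.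

Step 4
Reactants: 5 (4aR,5R,8R,8aR)-5-methyl-8-(prop-1-en-2-yl)octahydronaphthalen-2(1H)-one
Product: 6 (4aR,5R,8S,8aS)-5-methyl-8-(propan-2-yl)octahydronaphthalen-2(1H)-one
Conditions: H2 (1 atm), Pd/C (10 wt % palladium on carbon), EtOAc, 23 °C
Reagents that add atoms: none
Why: Heterogeneous catalytic hydrogenation of the 1,1-disubstituted alkene only; no stereocentre is created (the C8 and C8a descriptors change only through the priority rules).

Step 5
Reactants: 6 (4aR,5R,8S,8aS)-5-methyl-8-(propan-2-yl)octahydronaphthalen-2(1H)-one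
Product: 8 (4aR,5R,8S)-5-methyl-8-(propan-2-yl)-4,4a,5,6,7,8-hexahydronaphthalen-2(3H)-one, via silyl enol ether 7 (not isolated)
Conditions: TMSCl, NaI, Et3N, MeCN, 23 °C; then Pd(OAc)2 (10 mol %), O2 (1 atm), DMSO, 60 °C
Reagents that add atoms: none
Why: Saegusa–Ito dehydrogenation via the thermodynamic silyl enol ether, which for this cis-fused 2-decalone should form toward the ring-fusion side C1 (as for cis-fused 5β 3-keto steroids), so the C1=C8a enone results; the C8a centre is removed and C4a, C5 and C8 are untouched.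

Step 6
Reactants: 8 (4aR,5R,8S)-5-methyl-8-(propan-2-yl)-4,4a,5,6,7,8-hexahydronaphthalen-2(3H)-one
Product: 9 (4aR,5R,8S)-5-methyl-2-methylidene-8-(propan-2-yl)-2,3,4,4a,5,6,7,8-octahydronaphthalene
Conditions: Ph3PCH3Br, KOt-Bu, THF, 0 → 23 °C
Reagents that add atoms: methyltriphenylphosphonium bromide, C[P+](c1ccccc1)(c1ccccc1)c1ccccc1.[Br-]
Why: Wittig methylenation of the enone carbonyl with the non-stabilised ylide; the resulting diene is locked s-trans and can later react only as a 2π partner.

Step 7
Reactants: 10 methyl 4-methyl-3-oxopentanoate; 11 prop-2-en-1-ol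
Product: 12 prop-2-en-1-yl 4-methyl-3-oxopentanoate
Conditions: DMAP (10 mol %), 4 Å molecular sieves, toluene, reflux
Reagents that add atoms: none
Why: Transesterification of a β-keto ester, driven by removal of methanol, installs the allyl group that allows neutral removal of the ester later.

Step 8
Reactants: 9 (4aR,5R,8S)-5-methyl-2-methylidene-8-(propan-2-yl)-2,3,4,4a,5,6,7,8-octahydronaphthalene; 12 prop-2-en-1-yl 4-methyl-3-oxopentanoate; 13 2-methylpropanal
Product: 15 prop-2-en-1-yl (2S,4R,4a'R,5'R,8'S)-5'-methyl-4,6,8'-tri(propan-2-yl)-3,3',4,4',4a',5',6',7'-octahydro-8'H-spiro[pyran-2,2'-naphthalene]-5-carboxylate, via alkylidene keto ester 14 (not isolated)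
Conditions: ethylenediammonium diacetate (10 mol %), 4 Å molecular sieves, toluene, 23 → 100 °C
Reagents that add atoms: none
Why: Domino Knoevenagel condensation/inverse-electron-demand hetero-Diels–Alder reaction: the 1-oxadiene 14 (ketone oxygen as terminus, isopropyl outside) adds to the exocyclic methylene with oxygen at the tertiary allylic carbon, from the ring face syn to the C5' methyl and anti to the axial C8' isopropyl group, with the ring alkene endo, which should set the spiro centre C2 (S) and C4 (R).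

Step 9
Reactants: 15 prop-2-en-1-yl (2S,4R,4a'R,5'R,8'S)-5'-methyl-4,6,8'-tri(propan-2-yl)-3,3',4,4',4a',5',6',7'-octahydro-8'H-spiro[pyran-2,2'-naphthalene]-5-carboxylate
Product: 17 (2S,4R,4a'R,5'R,8'S)-5'-methyl-4,6,8'-tri(propan-2-yl)-3,3',4,4',4a',5',6',7'-octahydro-8'H-spiro[pyran-2,2'-naphthalene], via carboxylic acid 16 (not isolated)
Conditions: Pd(PPh3)4 (5 mol %), morpholine (3 equiv), THF, 23 °C; then toluene, 100 °C
Reagents that add atoms: none
Why: Tsuji–Trost deallylation gives the β-alkoxyacrylic acid, whose thermal protodecarboxylation (ipso-protonation of the enol ether carbon, loss of CO2) removes the activating group and frees C5 of the pyran; no stereocentre is touched.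

Step 10
Reactants: 18 2-methylpropanedioic acid (methylmalonic acid)
Product: 19 2-methylpropanedioyl dichloride (methylmalonyl dichloride)
Conditions: SOCl2 (3 equiv), 50 °C; distillation
Reagents that add atoms: thionyl chloride, O=S(Cl)Cl
Why: Standard conversion of a carboxylic acid into its acid chloride via the chlorosulfite (nucleophilic acyl substitution).

Step 11
Reactants: 17 (2S,4R,4a'R,5'R,8'S)-5'-methyl-4,6,8'-tri(propan-2-yl)-3,3',4,4',4a',5',6',7'-octahydro-8'H-spiro[pyran-2,2'-naphthalene]; 19 2-methylpropanedioyl dichloride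
Product: 21 (2S,4R,4a'R,5'R,8'S)-7-hydroxy-5',6,8,8-tetramethyl-4,8'-di(propan-2-yl)-3,3',4,4',4a',5',6',7'-octahydro-8'H-spiro[chromene-2,2'-naphthalen]-5(8H)-one, via keto acid chloride 20 (not isolated)
Conditions: 19 (1.3 equiv, slow addition), 2,6-di-tert-butyl-4-methylpyridine (2.6 equiv), CH2Cl2, −30 → 23 °C, then 40 °C
Reagents that add atoms: none
Why: Effenberger-type [3+3] cyclization: the nucleophilic enol ether carbon of 17 is C-acylated by one acid chloride of 19 (the C4a–C5 bond) and the oxocarbenium ion loses its proton to the buffer to give the β-alkoxy enone 20; its γ-CH (the isopropyl methine) then becomes nucleophilic through the dienol (2-alkoxydiene) tautomer and attacks the second acid chloride, creating the C7–C8 bond and the gem-dimethyl quaternary centre. The closest known reaction type is the Effenberger cyclization of cycloalkanone enol ethers with malonyl dichloride, which builds the bicyclo[3.3.1]nonane-2,4,9-trione core of polyprenylated acylphloroglucinols and also forms fully substituted α'-carbons. Ring A closes by a 6-(enolendo)-exo-trig acylation. No stereocentre is formed, and the five existing ones (C2, C4, C4a', C5', C8') carry no acidic hydrogen under these conditions. The step needs C- rather than O-cyclization and survival of the tertiary allylic spiro ether: the enol oxygen is locked in the pyran ring, so the pyranone channel open to acyclic enol ethers is closed and O1 is fixed at C8a; the symmetric bis-electrophile removes any regiochemical question; and the hindered pyridine keeps the medium free of HCl so that the C2–O1 bond should not ionise.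

Step 12
Reactants: 21 (2S,4R,4a'R,5'R,8'S)-7-hydroxy-5',6,8,8-tetramethyl-4,8'-di(propan-2-yl)-3,3',4,4',4a',5',6',7'-octahydro-8'H-spiro[chromene-2,2'-naphthalen]-5(8H)-one
Product: 22 (2S,4R,4a'R,5'R,8'S)-7-methoxy-5',6,8,8-tetramethyl-4,8'-di(propan-2-yl)-3,3',4,4',4a',5',6',7'-octahydro-8'H-spiro[chromene-2,2'-naphthalen]-5(8H)-one (CNP0194760.3)
Conditions: TMSCHN2 (2 equiv), MeOH–toluene (1:4), 0 → 23 °C
Reagents that add atoms: (trimethylsilyl)diazomethane, C[Si](C)(C)C=[N+]=[N-]
Why: O-Methylation of a vinylogous acid by diazomethane generated in situ (proton transfer, then collapse of the methyldiazonium–enolate ion pair), which excludes C-methylation; the C7 oxygen should be alkylated preferentially because the enolate charge sits mainly there when the C5 carbonyl keeps its vinylogous-ester conjugation with O1, giving the cross-conjugated methyl enol ether of the target.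

**Compound list**

1 | (3R)-3,7-dimethyloct-6-enal, (R)-citronellal | O=CC[C@H](C)CCC=C(C)C | starting material
2 | but-3-en-2-one | CC(=O)C=C | starting material
3 | (2R,3R)-3,7-dimethyl-2-(3-oxobutyl)oct-6-enal | O=C[C@H](CCC(C)=O)[C@H](C)CCC=C(C)C | intermediate
4 | (4R)-4-[(2R)-6-methylhept-5-en-2-yl]cyclohex-2-en-1-one | O=C1C=C[C@@H]([C@H](C)CCC=C(C)C)CC1 | intermediate
5 | (4aR,5R,8R,8aR)-5-methyl-8-(prop-1-en-2-yl)octahydronaphthalen-2(1H)-one | O=C1C[C@H]2[C@H](C(C)=C)CC[C@@H](C)[C@H]2CC1 | intermediate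
6 | (4aR,5R,8S,8aS)-5-methyl-8-(propan-2-yl)octahydronaphthalen-2(1H)-one | O=C1C[C@H]2[C@H](C(C)C)CC[C@@H](C)[C@H]2CC1 | intermediate
7 | trimethyl{[(4aR,5R,8S,8aS)-5-methyl-8-(propan-2-yl)-3,4,4a,5,6,7,8,8a-octahydronaphthalen-2-yl]oxy}silane | C[Si](C)(C)OC1=C[C@H]2[C@H](C(C)C)CC[C@@H](C)[C@H]2CC1 | intermediate (not isolated)
8 | (4aR,5R,8S)-5-methyl-8-(propan-2-yl)-4,4a,5,6,7,8-hexahydronaphthalen-2(3H)-one | O=C1C=C2[C@H](C(C)C)CC[C@@H](C)[C@H]2CC1 | intermediate
9 | (4aR,5R,8S)-5-methyl-2-methylidene-8-(propan-2-yl)-2,3,4,4a,5,6,7,8-octahydronaphthalene | C=C1C=C2[C@H](C(C)C)CC[C@@H](C)[C@H]2CC1 | intermediate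
10 | methyl 4-methyl-3-oxopentanoate | COC(=O)CC(=O)C(C)C | starting material
11 | prop-2-en-1-ol | C=CCO | starting material
12 | prop-2-en-1-yl 4-methyl-3-oxopentanoate | C=CCOC(=O)CC(=O)C(C)C | intermediate
13 | 2-methylpropanal | CC(C)C=O | starting material
14 | prop-2-en-1-yl 4-methyl-2-(2-methylpropylidene)-3-oxopentanoate (E/Z mixture) | C=CCOC(=O)C(=CC(C)C)C(=O)C(C)C | intermediate (not isolated)
15 | prop-2-en-1-yl (2S,4R,4a'R,5'R,8'S)-5'-methyl-4,6,8'-tri(propan-2-yl)-3,3',4,4',4a',5',6',7'-octahydro-8'H-spiro[pyran-2,2'-naphthalene]-5-carboxylate | C=CCOC(=O)C1=C(C(C)C)O[C@]2(C=C3[C@H](C(C)C)CC[C@@H](C)[C@H]3CC2)C[C@@H]1C(C)C | intermediate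
16 | (2S,4R,4a'R,5'R,8'S)-5'-methyl-4,6,8'-tri(propan-2-yl)-3,3',4,4',4a',5',6',7'-octahydro-8'H-spiro[pyran-2,2'-naphthalene]-5-carboxylic acid | OC(=O)C1=C(C(C)C)O[C@]2(C=C3[C@H](C(C)C)CC[C@@H](C)[C@H]3CC2)C[C@@H]1C(C)C | intermediate (not isolated)
17 | (2S,4R,4a'R,5'R,8'S)-5'-methyl-4,6,8'-tri(propan-2-yl)-3,3',4,4',4a',5',6',7'-octahydro-8'H-spiro[pyran-2,2'-naphthalene] | C1=C(C(C)C)O[C@]2(C=C3[C@H](C(C)C)CC[C@@H](C)[C@H]3CC2)C[C@@H]1C(C)C | intermediate
18 | 2-methylpropanedioic acid | CC(C(=O)O)C(=O)O | starting material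
19 | 2-methylpropanedioyl dichloride | CC(C(=O)Cl)C(=O)Cl | intermediate
20 | 2-methyl-3-oxo-3-[(2S,4R,4a'R,5'R,8'S)-5'-methyl-4,6,8'-tri(propan-2-yl)-3,3',4,4',4a',5',6',7'-octahydro-8'H-spiro[pyran-2,2'-naphthalen]-5-yl]propanoyl chloride (both epimers at the methyl-bearing carbon) | ClC(=O)C(C)C(=O)C1=C(C(C)C)O[C@]2(C=C3[C@H](C(C)C)CC[C@@H](C)[C@H]3CC2)C[C@@H]1C(C)C | intermediate (not isolated)
21 | (2S,4R,4a'R,5'R,8'S)-7-hydroxy-5',6,8,8-tetramethyl-4,8'-di(propan-2-yl)-3,3',4,4',4a',5',6',7'-octahydro-8'H-spiro[chromene-2,2'-naphthalen]-5(8H)-one | OC1=C(C)C(=O)C2=C(O[C@]3(C=C4[C@H](C(C)C)CC[C@@H](C)[C@H]4CC3)C[C@@H]2C(C)C)C1(C)C | intermediate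
22 | (2S,4R,4a'R,5'R,8'S)-7-methoxy-5',6,8,8-tetramethyl-4,8'-di(propan-2-yl)-3,3',4,4',4a',5',6',7'-octahydro-8'H-spiro[chromene-2,2'-naphthalen]-5(8H)-one | COC1=C(C)C(=O)C2=C(O[C@]3(C=C4[C@H](C(C)C)CC[C@@H](C)[C@H]4CC3)C[C@@H]2C(C)C)C1(C)C | target

**Step count and risks**

Total step count: 12. Longest linear sequence: 10 steps (1–6, 8, 9, 11, 12); steps 7 and 10 each prepare one building block.

Steps most likely to fail:

Step 11. The tertiary allylic C2–O1 bond may ionise at the oxocarbenium stage, the bis-acid chloride may be lost through ketene oligomerisation, or the sequence may stall after the first C-acylation because the hindered isopropyl methine does not engage the second acyl chloride. The fallback sets out from 17 and separates the two bond formations into an electrophilic step and an anionic step. C-acylation of 17 with methyl 3-chloro-2-methyl-3-oxopropanoate (pyridine, CH2Cl2, 0 °C) should give methyl 2-methyl-3-oxo-3-[(2S,4R,4a'R,5'R,8'S)-5'-methyl-4,6,8'-tri(propan-2-yl)-3,3',4,4',4a',5',6',7'-octahydro-8'H-spiro[pyran-2,2'-naphthalen]-5-yl]propanoate F1. Its dianion (LiHMDS, 2.2 equiv, THF, −78 → 23 °C; β-keto ester enolate plus γ-deprotonation at the isopropyl CH) should then close ring A by a vinylogous Dieckmann condensation. After mildly acidic work-up the route is rejoined at 21.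

Step 8. The acyclic alkylidene β-keto ester may be too unreactive toward the non-activated exocyclic alkene, so that an ene reaction or isomerisation of the diene competes, or addition may occur with poor facial or endo selectivity. The fallback sets out from 9 and uses the much more reactive alkylidene derivative of Meldrum's acid. Condensation of 9, 13 and 2,2-dimethyl-1,3-dioxane-4,6-dione (ethylenediammonium diacetate, MeCN, 23–50 °C) should give the cycloadduct (5R,7S)-2,2-dimethyl-5-(propan-2-yl)-5,6-dihydro-4H-pyrano[2,3-d][1,3]dioxin-4-one spiro-fused at C7 to C2' of the decalin F2. Heating in wet pyridine (100 °C) removes acetone and CO2 to give the δ-lactone (4S)-4-(propan-2-yl)oxan-2-one spiro-fused at C6 (S) to C2' of the decalin F3. KHMDS and (PhO)2P(O)Cl (THF, −78 °C) convert it into the ketene acetal phosphate, diphenyl (2S,4R,4a'R,5'R,8'S)-5'-methyl-4,8'-di(propan-2-yl)-3,3',4,4',4a',5',6',7'-octahydro-8'H-spiro[pyran-2,2'-naphthalen]-6-yl phosphate F4. Cross-coupling of F4 with i-PrMgCl under Fe(acac)3 catalysis (THF/NMP, −20 °C) rejoins the route at 17.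

Step 3. The mono-activated enone may be too weak an enophile, so that cationic pathways (chloride capture, hydride shift, cyclobutane formation, or loss of the C8 proton to a tetrasubstituted alkene) outrun the concerted ene reaction. The fallback sets out from 3, closes ring 2 on the aldehyde, and builds ring 1 afterwards under kinetic control. Carbonyl-ene cyclization of 3 (ZnBr2, CH2Cl2, 0 °C) should give 4-[(1R,2R,3S,6R)-2-hydroxy-6-methyl-3-(prop-1-en-2-yl)cyclohexyl]butan-2-one F5. Hydrogenation (H2, Pd/C, EtOAc) gives 4-[(1R,2S,3S,6R)-2-hydroxy-6-methyl-3-(propan-2-yl)cyclohexyl]butan-2-one F6. Buffered Dess–Martin oxidation gives (2S,5R,6R)-5-methyl-6-(3-oxobutyl)-2-(propan-2-yl)cyclohexan-1-one F7. The kinetic methyl-ketone enolate of F7 (LDA, THF, −78 °C) should cyclise without epimerising the axial side chain to (4aR,5R,8S,8aR)-8a-hydroxy-5-methyl-8-(propan-2-yl)octahydronaphthalen-2(1H)-one F8. Trifluoroacetylation and E1cB elimination ((CF3CO)2O, Et3N, DMAP, then DBU) rejoin the route at 8.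

Further compounds
F1 | step 11 | methyl 2-methyl-3-oxo-3-[(2S,4R,4a'R,5'R,8'S)-5'-methyl-4,6,8'-tri(propan-2-yl)-3,3',4,4',4a',5',6',7'-octahydro-8'H-spiro[pyran-2,2'-naphthalen]-5-yl]propanoate | COC(=O)C(C)C(=O)C1=C(C(C)C)O[C@]2(C=C3[C@H](C(C)C)CC[C@@H](C)[C@H]3CC2)C[C@@H]1C(C)C
F2 | step 8 | (5R,7S)-2,2-dimethyl-5-(propan-2-yl)-5,6-dihydro-4H-pyrano[2,3-d][1,3]dioxin-4-one spiro-fused at C7 to C2' of the (4a'R,5'R,8'S)-decalin | CC1(C)OC(=O)C2=C(O1)O[C@]1(C=C3[C@H](C(C)C)CC[C@@H](C)[C@H]3CC1)C[C@@H]2C(C)C
F3 | step 8 | (4S)-4-(propan-2-yl)oxan-2-one spiro-fused at C6 (S) to C2' of the (4a'R,5'R,8'S)-decalin | O=C1O[C@]2(C=C3[C@H](C(C)C)CC[C@@H](C)[C@H]3CC2)C[C@H](C(C)C)C1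
F4 | step 8 | diphenyl (2S,4R,4a'R,5'R,8'S)-5'-methyl-4,8'-di(propan-2-yl)-3,3',4,4',4a',5',6',7'-octahydro-8'H-spiro[pyran-2,2'-naphthalen]-6-yl phosphate | C1=C(OP(=O)(Oc2ccccc2)Oc2ccccc2)O[C@]2(C=C3[C@H](C(C)C)CC[C@@H](C)[C@H]3CC2)C[C@@H]1C(C)C
F5 | step 3 | 4-[(1R,2R,3S,6R)-2-hydroxy-6-methyl-3-(prop-1-en-2-yl)cyclohexyl]butan-2-one | CC(=O)CC[C@@H]1[C@H](C)CC[C@@H](C(C)=C)[C@@H]1O
F6 | step 3 | 4-[(1R,2S,3S,6R)-2-hydroxy-6-methyl-3-(propan-2-yl)cyclohexyl]butan-2-one | CC(=O)CC[C@@H]1[C@H](C)CC[C@@H](C(C)C)[C@@H]1O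
F7 | step 3 | (2S,5R,6R)-5-methyl-6-(3-oxobutyl)-2-(propan-2-yl)cyclohexan-1-one | CC(=O)CC[C@@H]1[C@H](C)CC[C@@H](C(C)C)C1=O
F8 | step 3 | (4aR,5R,8S,8aR)-8a-hydroxy-5-methyl-8-(propan-2-yl)octahydronaphthalen-2(1H)-one | O=C1C[C@@]2(O)[C@H](C(C)C)CC[C@@H](C)[C@H]2CC1
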